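## The problem

Schizotenuin A (29) is a 2-arylbenzofuran (numbered O1, C2, C3, C3a, C4 to C7, C7a) whose furan ring carries a 3,4-dihydroxyphenyl group at C2 and a carboxyl at C3, and whose benzo ring carries an (E)-propenoate at C5 and a hydroxyl at C7. Both carboxyls are esterified with the secondary hydroxyl of (R)-3-(3,4-dihydroxyphenyl)lactic acid. The core must therefore be built as a fully substituted furan fused to a benzene ring that is substituted only at C5 and C7, with four different groups placed without ambiguity. The only stereocenters are the two R carbinol carbons of the lactic acid units; they lie far from each other and from the flat core, so neither can control the other, and each is best brought in intact from the chiral pool. Both centres sit alpha to a carboxyl and bear an acyloxy group, so base threatens epimerization and ester cleavage. The molecule also holds three catechols and a phenol that oxidize easily, two free acids, and an electron-poor C=C that rules out hydrogenolysis, so all protecting groups must fall in one near-neutral operation at the end. The feature that opens the route is the benzo ring itself, with oxygen at C7, carbon at C5 and hydrogen at C4 and C6. This is the pattern formed when an alkylidenesuccinic half-ester on furan C4 closes as a dienylketene onto the free alpha carbon C5 of the furan, while the other neighbour, furan C3, is blocked by the carboxyl the target needs there.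

## Retrosynthesis

**29 from 28 (nine O–allyl bonds).** The last step can only be a deprotection, and the seven phenols and two acids of 29 decide its kind. Acid-labile acetals would release formaldehyde equivalents beside catechols and expose the ester links to acid; benzyl groups would need hydrogenolysis, which would saturate the propenoate. All nine groups are therefore masked as allyl ethers and allyl esters in 28 and cut with zerovalent palladium. 28 is no simpler in skeleton, but it is stable to air and chromatography. The forward reaction must ionize aryl allyl ethers and allyl esters alike while leaving the E-alkene and both alpha-acyloxy esters alone.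

**28 from 27 and 26 (the C=C of the propenoate).** Cutting the alkene gives aldehyde 27 and phosphonate 26. The neighbouring cut, the acyl–oxygen bond of the cinnamate, would require a free cinnamic acid on the core and a second esterification late in the route. A Heck-type cut would need a C5 halide that the ring construction does not supply. The olefination is asked to be E-selective under a base too weak to enolize either alpha-acyloxy ester. Phosphonate 26 is the ester of alcohol 24 with acid 25.

**27 from 22 and 24 (the acyl–oxygen bond at C3).** This cut separates the achiral core acid 22 from the chiral alcohol 24. The same alcohol 24 serves both side chains, and it comes in one step from (R)-danshensu 23, so both stereocenters are bought, not made. The esterification is placed before the olefination so that the crowded acid is joined to the smaller partner. It must not break the carbinol C–O bond, so that R is retained.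

**22 back to 17 (functional-group changes on the core).** The two carboxyl carbons of the core must be told apart: C5 is wanted as an aldehyde, C3 as a free acid. They are given different esters from the outset, methyl at C5 and tert-butyl at C3. Acid 22 then comes from tert-butyl ester 21 by acidolysis, aldehyde 21 from alcohol 20, and 20 from diester 19 by a hydride reduction that takes the unhindered methyl ester only. 19 comes from acetate 17 by exchanging acetyl for allyl: methanolysis leaves the potassium phenoxide 18, which is alkylated in the same flask. The tert-butyl group is chosen for C3 because it also resists the alkoxide of the Stobbe step, where an exchangeable ester next to the aldehyde would be at risk.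

**17 from 12 (the C7–C7a bond and the whole benzo ring).** Cutting C7–C7a opens the benzo ring to the E half-ester 12, a furan carrying a four-carbon acid chain at C4. Compared with annulating a furan onto a preformed, differentially substituted benzene, this cut removes all regiochemical questions on the benzo ring. The C5 carbon and C7 oxygen come from the succinate unit, and closure can only occur at the free furan alpha carbon. The forward reaction passes through anhydride 13, ketene 14, dienone 15 and phenol 16. It requires the E geometry of 12 and a medium that spares the tert-butyl ester and the allyl ethers.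

**12 from 9 and 10 (the exocyclic C=C).** The alkene between the future C4 and C5 is cut by a Stobbe condensation of furan aldehyde 9 with dimethyl succinate 10, through lactone 11. This one step installs the acid arm, the C5 methyl ester and the required geometry. It is preferred to a stepwise olefination followed by selective hydrolysis, which is kept in reserve.

**9 from 8, and 8 from 4 and 5 (furan C3–C4 and O1–C5 bonds).** Aldehyde 9 is the oxidation product of chloromethylfuran 8. The furan is cut into keto ester 4 and 1,3-dichloroacetone 5 (Feist–Bénary), through hydroxydihydrofuran 6 and its sulfonate 7. The symmetry of 5 means either chloride can be displaced, and the one that remains becomes the C4 handle. The forward reaction must add to the ketone carbonyl before any C-alkylation, and must dehydrate without acid.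

**4 from 2 and 3, and 2 from 1.** The aroylacetate 4 is cut at its ketone–CH2 bond into ester 2 and tert-butyl acetate 3 (crossed Claisen). Ester 2 is the triply allylated form of 3,4-dihydroxybenzoic acid 1, so one alkylation supplies both the acyl donor and the catechol protection.

## Roads not taken

Alternative 1: flavanone ring contraction by an oxidative 1,2-aryl shift.
- Cut: the C3–C3a bond, unfolding the 2-aryl-3-carboxylate unit into flavanone A1.
- Forward key step: with PhI(OAc)2 (trivalent iodine) and H2SO4 in trimethyl orthoformate, or with Tl(NO3)3 (trivalent thallium), ring A would migrate from the carbonyl carbon to C3. The old carbonyl is expelled as a methyl ester, giving the trans-dihydrobenzofuran A2.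
- Merits: A1 is reached quickly by chalcone chemistry, and the contraction sets the C2 aryl and C3 ester in the right relation. The C5 bromide would allow a Heck reaction that installs the acrylate arm directly. This avoids the ester–alcohol–aldehyde detour of the chosen plan, so in core step count this road is as good or better.
- Weak points: the rearrangement has two competitors, a shift of the C2 aryl to C3 (isoflavone formation) and dehydrogenation to the flavone. In this target the C2 aryl is an electron-rich dialkoxyphenyl, the best migrating group present, while ring A is deactivated by bromine, so the substitution pattern favours the wrong shift. A2 also contains two stereocenters that must be erased by a further oxidation of an electron-rich system. Its benzyl ethers cannot be removed by hydrogenolysis beside the propenoate, and the thallium variant is toxic.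
- Comparison: the chosen plan offers a ring closure with only one possible site, no stereocenters made and destroyed, and protecting groups that suit the alkene.

Alternative 2: double enantioselective Passerini reaction on the core diacid.
- Cut: both ester C–O bonds and both carbinol-carbon-to-carbonyl bonds, reducing the target to diacid A3, aldehyde A4 and isocyanide A5.
- Forward key step: two Passerini reactions under a chiral phosphoric acid of the 3,3'-diaryl-BINOL type would give A6, with both stereocenters set by the catalyst.
- Merits: the convergence is unmatched, since both side chains and both centres arise in one step from achiral parts. The crowded C3 acid reacts as a nucleophile, which avoids the hindered esterification. In both respects it is better than the chosen plan.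
- Weak points: A4 is an enolizable arylacetaldehyde. Two electronically different acids must both react with the same high selectivity, and any shortfall gives diastereomers with remote centres that are hard to separate. Most seriously, A6 is a bis(secondary amide), not a diacid. Converting two N-tert-octyl amides into carboxylic acids next to two ester links of the same alpha-acyloxy carbonyl type, in an electron-rich polyphenol, has no mild solution. The benzyl ethers again conflict with the alkene.
- Comparison: the chosen plan takes both centres from 23 with certainty and ends at the free acids by a near-neutral deallylation. It pays with two separate fragment couplings.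

Alternative 3: three-component carbonylative cyclization installing the C3 ester.
- Cut: O1–C2, the bond from C3 to its carbonyl carbon, and the C3 ester C–O bond, giving alkynylphenol A7 (already carrying the C5 side chain), carbon monoxide and alcohol A8.
- Forward key step: PdI2 with KI and an oxidant (divalent palladium) would effect oxypalladation, CO insertion and alcoholysis to give A9.
- Merits: the furan ring, the C3 carbonyl and the hindered ester form in one step. No redox adjustment of a C5 ester is needed, and the route is probably shorter on paper. Here the alternative is better.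
- Weak points: this oxidative alkoxycarbonylation is normally run with the alcohol in large excess or as solvent. With about one equivalent of a precious, weakly nucleophilic alpha-hydroxy ester, protodepalladation and simple cycloisomerization to the C3-unsubstituted benzofuran are expected to compete. The acrylate of A7 may intercept the vinylpalladium intermediate, and the oxidizing, iodide-rich medium meets electron-rich acetal-protected arenes. Final removal of seven methoxymethyl groups by acid releases formaldehyde equivalents beside catechols.
- Comparison: the chosen plan uses stoichiometric steps of established type, alcohol 24 in near-equimolar amount, and a ring fusion fixed by blocked positions.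

Key step: step 6

Remark: (R)-danshensu 23 is taken as the free acid (with the sodium salt, step 11 needs one equivalent less K2CO3); "allyl" means prop-2-en-1-yl throughout.

## Steps

Step 1
Reactants: 1 3,4-dihydroxybenzoic acid
Product: 2 allyl 3,4-bis(allyloxy)benzoate
Conditions: allyl bromide (3.6 equiv), K2CO3, DMF, 60 °C
Reagents that add atoms: allyl bromide, C=CCBr
Why: Williamson etherification and carboxylate alkylation (SN2) under K2CO3 allylate all three acidic sites at once, giving the acyl donor for step 2 and a catechol protection that lasts to the final step.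

Step 2
Reactants: 2 allyl 3,4-bis(allyloxy)benzoate; 3 tert-butyl acetate
Product: 4 tert-butyl 3-[3,4-bis(allyloxy)phenyl]-3-oxopropanoate
Conditions: LiN(SiMe3)2 (3.2 equiv), 3 (3 equiv), THF, −78 °C; add 2; −78 → 0 °C; aq. NH4Cl
Reagents that add atoms: none
Why: Crossed Claisen condensation; the lithium enolate of tert-butyl acetate acylates on the aryl ester with loss of allyl alkoxide, and the product is held as its enolate, which prevents a second addition and is the reason for the excess of enolate.

Step 3
Reactants: 4 tert-butyl 3-[3,4-bis(allyloxy)phenyl]-3-oxopropanoate; 5 1,3-dichloroacetone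
Product: 8 tert-butyl 2-[3,4-bis(allyloxy)phenyl]-4-(chloromethyl)furan-3-carboxylate, via hydroxydihydrofuran 6 (not isolated), via tertiary methanesulfonate 7 (not isolated)
Conditions: iPr2NEt, MeCN, 0 °C → rt; then MsCl, iPr2NEt, 0 °C → rt
Reagents that add atoms: none
Why: Feist–Bénary furan synthesis; the enol carbon of 4 adds to the strongly electrophilic carbonyl of 5 and the enol oxygen displaces one chloride to give 6, whose tertiary hydroxyl is sulfonylated to 7 and lost with the C5 proton to aromatize the ring without acid, which the tert-butyl ester would not tolerate. The symmetry of 5 makes the choice of chloride irrelevant and leaves the second CH2Cl at C4; a hindered amine is used so that the chloromethyl groups are not quaternized.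

Step 4
Reactants: 8 tert-butyl 2-[3,4-bis(allyloxy)phenyl]-4-(chloromethyl)furan-3-carboxylate
Product: 9 tert-butyl 2-[3,4-bis(allyloxy)phenyl]-4-formylfuran-3-carboxylate
Conditions: N-methylmorpholine N-oxide (3 equiv), KI (cat.), MeCN, 50 °C
Reagents that add atoms: N-methylmorpholine N-oxide, C[N+]1([O-])CCOCC1
Why: Amine N-oxide oxidation of an activated primary halide (Kornblum-type); iodide-assisted O-alkylation of the N-oxide and fragmentation of the alkoxyammonium ion give the aldehyde without touching the allyl ethers or the ester.

Step 5
Reactants: 9 tert-butyl 2-[3,4-bis(allyloxy)phenyl]-4-formylfuran-3-carboxylate; 10 dimethyl succinate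
Product: 12 (E)-4-{5-[3,4-bis(allyloxy)phenyl]-4-(tert-butoxycarbonyl)furan-3-yl}-3-(methoxycarbonyl)but-3-enoic acid, via paraconate lactone 11 (not isolated)
Conditions: NaOMe, MeOH, 65 °C; then 1 M aq. HCl to pH 3, 0 °C
Reagents that add atoms: none
Why: Stobbe condensation; aldol addition of the succinate enolate, lactonization to 11 and irreversible base-induced ring opening give the half-ester with the acid on the CH2 arm and, as is usual for aryl aldehydes, the E geometry (furyl cis to CH2CO2H). Methoxide matches the methyl esters, and the hindered, donor-conjugated tert-butyl ester should neither exchange nor capture the aldolate.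

Step 6
Reactants: 12 (E)-4-{5-[3,4-bis(allyloxy)phenyl]-4-(tert-butoxycarbonyl)furan-3-yl}-3-(methoxycarbonyl)but-3-enoic acid
Product: 17 3-tert-butyl 5-methyl 7-acetoxy-2-[3,4-bis(allyloxy)phenyl]benzofuran-3,5-dicarboxylate, via mixed anhydride 13 (not isolated), via dienylketene 14 (not isolated), via dienone 15 (not isolated), via phenol 16 (not isolated)
Conditions: Ac2O, NaOAc, 120 °C
Reagents that add atoms: acetic anhydride, CC(=O)OC(C)=O
Why: Acetic anhydride converts the acid into mixed anhydride 13, and acetate removes the doubly activated alpha proton with loss of acetate to give dienylketene 14, in which the ketene C=C, the exocyclic C=C and the furan C4=C5 bond form a hexatriene. Thermal disrotatory six-electron electrocyclization joins the ketene carbon to furan C5 (the C7–C7a bond) and gives dienone 15, which tautomerizes to phenol 16 and is acetylated in the same pot. The closest known reaction type is the Stobbe half-ester benzannulation that converts arylidene- and furylmethylene-succinic half-esters into acetoxynaphthoates and 7-acetoxybenzofuran-5-carboxylates; the equivalent description as acylation of the nucleophilic furan alpha carbon by the anhydride leads to the same product. The only ring closed is the six-membered benzo ring, by this electrocyclization; no stereocenter survives, since the sp3 carbon of 15 is lost on aromatization. The step needs selectivity between the two ring carbons flanking the side chain: C3 carries the tert-butyl ester and could not aromatize after attack, whereas C5 is unsubstituted and is the alpha position of the furan, activated by O1 and by the C2 aryl group. It also needs the E geometry of 12, which holds the furan cis to the CH2 arm. NaOAc buffers the medium so that the tert-butyl ester survives, and the temperature is well below that of Claisen rearrangement of the aryl allyl ethers.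

Step 7
Reactants: 17 3-tert-butyl 5-methyl 7-acetoxy-2-[3,4-bis(allyloxy)phenyl]benzofuran-3,5-dicarboxylate
Product: 19 3-tert-butyl 5-methyl 7-(allyloxy)-2-[3,4-bis(allyloxy)phenyl]benzofuran-3,5-dicarboxylate, via potassium phenoxide 18 (not isolated)
Conditions: K2CO3, MeOH, rt; evaporate; allyl bromide, DMF, rt
Reagents that add atoms: allyl bromide, C=CCBr
Why: Carbonate-promoted methanolysis of the aryl acetate (degenerate at the methyl ester, too slow at the tert-butyl ester) leaves the C7 oxygen as potassium phenoxide 18, which stays in the flask as the salt after evaporation. Williamson O-allylation (SN2) of 18 in DMF then puts the C7 oxygen under the same protecting group as the other phenols.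

Step 8
Reactants: 19 3-tert-butyl 5-methyl 7-(allyloxy)-2-[3,4-bis(allyloxy)phenyl]benzofuran-3,5-dicarboxylate
Product: 20 tert-butyl 7-(allyloxy)-2-[3,4-bis(allyloxy)phenyl]-5-(hydroxymethyl)benzofuran-3-carboxylate
Conditions: LiBH4, THF, MeOH (2 equiv), 0 → 40 °C
Reagents that add atoms: none
Why: Chemoselective borohydride reduction; LiBH4 reduces the unhindered aryl methyl ester, while the tert-butyl ester at C3, crowded and deactivated as a vinylogous carbonate, should not be attacked at this temperature.

Step 9
Reactants: 20 tert-butyl 7-(allyloxy)-2-[3,4-bis(allyloxy)phenyl]-5-(hydroxymethyl)benzofuran-3-carboxylate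
Product: 21 tert-butyl 7-(allyloxy)-2-[3,4-bis(allyloxy)phenyl]-5-formylbenzofuran-3-carboxylate
Conditions: MnO2, CH2Cl2, rt
Reagents that add atoms: none
Why: MnO2 oxidation of a benzylic alcohol stops at the aldehyde and leaves allyl ethers and the ester alone.

Step 10
Reactants: 21 tert-butyl 7-(allyloxy)-2-[3,4-bis(allyloxy)phenyl]-5-formylbenzofuran-3-carboxylate
Product: 22 7-(allyloxy)-2-[3,4-bis(allyloxy)phenyl]-5-formylbenzofuran-3-carboxylic acid
Conditions: TFA–CH2Cl2 (1:3), 0 °C → rt
Reagents that add atoms: none
Why: Acidolysis of the tert-butyl ester by alkyl–oxygen cleavage with loss of 2-methylpropene; aryl allyl ethers and the aldehyde tolerate brief exposure to TFA at or below room temperature.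

Step 11
Reactants: 23 (R)-3-(3,4-dihydroxyphenyl)-2-hydroxypropanoic acid ((R)-danshensu)
Product: 24 allyl (R)-3-[3,4-bis(allyloxy)phenyl]-2-hydroxypropanoate
Conditions: allyl bromide (3.5 equiv), K2CO3, DMF, rt
Reagents that add atoms: allyl bromide, C=CCBr
Why: SN2 alkylation of the carboxylate and the two phenoxides under K2CO3; the secondary hydroxyl is not deprotonated by carbonate and stays free, and the stereocenter, which takes no part and is not enolized under these conditions, keeps its R configuration.

Step 12
Reactants: 24 allyl (R)-3-[3,4-bis(allyloxy)phenyl]-2-hydroxypropanoate; 25 2-(diethoxyphosphoryl)acetic acid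
Product: 26 allyl (R)-3-[3,4-bis(allyloxy)phenyl]-2-[2-(diethoxyphosphoryl)acetoxy]propanoate
Conditions: EDC·HCl, DMAP (cat.), CH2Cl2, 0 °C → rt
Reagents that add atoms: none
Why: Steglich esterification (carbodiimide activation, acyl transfer by 4-(dimethylamino)pyridine) of an unhindered acid; the carbinol C–O bond is not broken, so the R configuration is retained.

Step 13
Reactants: 22 7-(allyloxy)-2-[3,4-bis(allyloxy)phenyl]-5-formylbenzofuran-3-carboxylic acid; 24 allyl (R)-3-[3,4-bis(allyloxy)phenyl]-2-hydroxypropanoate
Product: 27 (R)-1-(allyloxy)-3-[3,4-bis(allyloxy)phenyl]-1-oxopropan-2-yl 7-(allyloxy)-2-[3,4-bis(allyloxy)phenyl]-5-formylbenzofuran-3-carboxylate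
Conditions: EDC·HCl, DMAP (1 equiv), CH2Cl2, 0 °C → rt
Reagents that add atoms: none
Why: Steglich esterification; the acid is activated as its O-acylisourea and passed by 4-(dimethylamino)pyridine to the secondary hydroxyl of 24, whose C–O bond is not broken, so R is retained. A full equivalent of the acyl-transfer agent is used because the acid is flanked by the C2 aryl group.

Step 14
Reactants: 27 (R)-1-(allyloxy)-3-[3,4-bis(allyloxy)phenyl]-1-oxopropan-2-yl 7-(allyloxy)-2-[3,4-bis(allyloxy)phenyl]-5-formylbenzofuran-3-carboxylate; 26 allyl (R)-3-[3,4-bis(allyloxy)phenyl]-2-[2-(diethoxyphosphoryl)acetoxy]propanoate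
Product: 28 nona-allyl schizotenuin A (bis(allyl ester) heptakis(allyl ether) of the target)
Conditions: LiCl, iPr2NEt, MeCN, rt
Reagents that add atoms: none
Why: Horner–Wadsworth–Emmons olefination under Masamune–Roush conditions; the lithium-chelated stabilized phosphonate gives the E-alkene, and the weak amine base should not enolize either alpha-acyloxy ester, so both R centres persist.

Step 15
Reactants: 28 nona-allyl schizotenuin A
Product: 29 schizotenuin A
Conditions: Pd(PPh3)4 (10 mol %), morpholine (excess), degassed THF, rt, argon; then aq. HCl to pH 2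
Reagents that add atoms: none
Why: Tsuji–Trost deallylation; zerovalent palladium ionizes each allyl ester and aryl allyl ether to a pi-allyl complex, which morpholine captures irreversibly. The medium is close to neutral, so the two ester links, the E-alkene and both stereocenters should not be affected.

## Compound list

1 | 3,4-dihydroxybenzoic acid | O=C(O)c1ccc(O)c(O)c1 | starting material
2 | allyl 3,4-bis(allyloxy)benzoate | C=CCOC(=O)c1ccc(OCC=C)c(OCC=C)c1 | intermediate
3 | tert-butyl acetate | CC(=O)OC(C)(C)C | starting material
4 | tert-butyl 3-[3,4-bis(allyloxy)phenyl]-3-oxopropanoate | CC(C)(C)OC(=O)CC(=O)c1ccc(OCC=C)c(OCC=C)c1 | intermediate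
5 | 1,3-dichloroacetone | O=C(CCl)CCl | starting material
6 | tert-butyl 2-[3,4-bis(allyloxy)phenyl]-4-(chloromethyl)-4-hydroxy-4,5-dihydrofuran-3-carboxylate (racemic; not isolated) | CC(C)(C)OC(=O)C1=C(c2ccc(OCC=C)c(OCC=C)c2)OCC1(O)CCl | intermediate
7 | tert-butyl 2-[3,4-bis(allyloxy)phenyl]-4-(chloromethyl)-4-(methylsulfonyloxy)-4,5-dihydrofuran-3-carboxylate (racemic; not isolated) | CC(C)(C)OC(=O)C1=C(c2ccc(OCC=C)c(OCC=C)c2)OCC1(CCl)OS(C)(=O)=O | intermediate
8 | tert-butyl 2-[3,4-bis(allyloxy)phenyl]-4-(chloromethyl)furan-3-carboxylate | CC(C)(C)OC(=O)c1c(CCl)coc1-c1ccc(OCC=C)c(OCC=C)c1 | intermediate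
9 | tert-butyl 2-[3,4-bis(allyloxy)phenyl]-4-formylfuran-3-carboxylate | CC(C)(C)OC(=O)c1c(C=O)coc1-c1ccc(OCC=C)c(OCC=C)c1 | intermediate
10 | dimethyl succinate | COC(=O)CCC(=O)OC | starting material
11 | methyl 2-{5-[3,4-bis(allyloxy)phenyl]-4-(tert-butoxycarbonyl)furan-3-yl}-5-oxotetrahydrofuran-3-carboxylate (racemic diastereomers; not isolated) | COC(=O)C1CC(=O)OC1c1coc(-c2ccc(OCC=C)c(OCC=C)c2)c1C(=O)OC(C)(C)C | intermediate
12 | (E)-4-{5-[3,4-bis(allyloxy)phenyl]-4-(tert-butoxycarbonyl)furan-3-yl}-3-(methoxycarbonyl)but-3-enoic acid | OC(=O)C/C(C(=O)OC)=C\c1coc(-c2ccc(OCC=C)c(OCC=C)c2)c1C(=O)OC(C)(C)C | intermediate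
13 | acetic (E)-4-{5-[3,4-bis(allyloxy)phenyl]-4-(tert-butoxycarbonyl)furan-3-yl}-3-(methoxycarbonyl)but-3-enoic anhydride (not isolated) | CC(=O)OC(=O)C/C(C(=O)OC)=C\c1coc(-c2ccc(OCC=C)c(OCC=C)c2)c1C(=O)OC(C)(C)C | intermediate
14 | tert-butyl 2-[3,4-bis(allyloxy)phenyl]-4-[(1E)-2-(methoxycarbonyl)-4-oxobuta-1,3-dien-1-yl]furan-3-carboxylate (dienylketene; not isolated) | O=C=C/C(C(=O)OC)=C\c1coc(-c2ccc(OCC=C)c(OCC=C)c2)c1C(=O)OC(C)(C)C | intermediate
15 | 3-tert-butyl 5-methyl 2-[3,4-bis(allyloxy)phenyl]-7-oxo-7,7a-dihydrobenzofuran-3,5-dicarboxylate (racemic; not isolated) | COC(=O)C1=CC(=O)C2OC(c3ccc(OCC=C)c(OCC=C)c3)=C(C(=O)OC(C)(C)C)C2=C1 | intermediate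
16 | 3-tert-butyl 5-methyl 2-[3,4-bis(allyloxy)phenyl]-7-hydroxybenzofuran-3,5-dicarboxylate (not isolated) | COC(=O)c1cc(O)c2oc(-c3ccc(OCC=C)c(OCC=C)c3)c(C(=O)OC(C)(C)C)c2c1 | intermediate
17 | 3-tert-butyl 5-methyl 7-acetoxy-2-[3,4-bis(allyloxy)phenyl]benzofuran-3,5-dicarboxylate | COC(=O)c1cc(OC(C)=O)c2oc(-c3ccc(OCC=C)c(OCC=C)c3)c(C(=O)OC(C)(C)C)c2c1 | intermediate
18 | potassium 2-[3,4-bis(allyloxy)phenyl]-3-(tert-butoxycarbonyl)-5-(methoxycarbonyl)benzofuran-7-olate (not isolated) | COC(=O)c1cc([O-])c2oc(-c3ccc(OCC=C)c(OCC=C)c3)c(C(=O)OC(C)(C)C)c2c1.[K+] | intermediate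
19 | 3-tert-butyl 5-methyl 7-(allyloxy)-2-[3,4-bis(allyloxy)phenyl]benzofuran-3,5-dicarboxylate | COC(=O)c1cc(OCC=C)c2oc(-c3ccc(OCC=C)c(OCC=C)c3)c(C(=O)OC(C)(C)C)c2c1 | intermediate
20 | tert-butyl 7-(allyloxy)-2-[3,4-bis(allyloxy)phenyl]-5-(hydroxymethyl)benzofuran-3-carboxylate | OCc1cc(OCC=C)c2oc(-c3ccc(OCC=C)c(OCC=C)c3)c(C(=O)OC(C)(C)C)c2c1 | intermediate
21 | tert-butyl 7-(allyloxy)-2-[3,4-bis(allyloxy)phenyl]-5-formylbenzofuran-3-carboxylate | O=Cc1cc(OCC=C)c2oc(-c3ccc(OCC=C)c(OCC=C)c3)c(C(=O)OC(C)(C)C)c2c1 | intermediate
22 | 7-(allyloxy)-2-[3,4-bis(allyloxy)phenyl]-5-formylbenzofuran-3-carboxylic acid | O=Cc1cc(OCC=C)c2oc(-c3ccc(OCC=C)c(OCC=C)c3)c(C(=O)O)c2c1 | intermediate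
23 | (R)-3-(3,4-dihydroxyphenyl)-2-hydroxypropanoic acid ((R)-danshensu) | O[C@H](Cc1ccc(O)c(O)c1)C(=O)O | starting material
24 | allyl (R)-3-[3,4-bis(allyloxy)phenyl]-2-hydroxypropanoate | O[C@H](Cc1ccc(OCC=C)c(OCC=C)c1)C(=O)OCC=C | intermediate
25 | 2-(diethoxyphosphoryl)acetic acid | CCOP(=O)(OCC)CC(=O)O | starting material
26 | allyl (R)-3-[3,4-bis(allyloxy)phenyl]-2-[2-(diethoxyphosphoryl)acetoxy]propanoate | CCOP(=O)(OCC)CC(=O)O[C@H](Cc1ccc(OCC=C)c(OCC=C)c1)C(=O)OCC=C | intermediate
27 | (R)-1-(allyloxy)-3-[3,4-bis(allyloxy)phenyl]-1-oxopropan-2-yl 7-(allyloxy)-2-[3,4-bis(allyloxy)phenyl]-5-formylbenzofuran-3-carboxylate | O=Cc1cc(OCC=C)c2oc(-c3ccc(OCC=C)c(OCC=C)c3)c(C(=O)O[C@H](Cc3ccc(OCC=C)c(OCC=C)c3)C(=O)OCC=C)c2c1 | intermediate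
28 | nona-allyl schizotenuin A (both carboxyls as allyl esters, all seven phenols as allyl ethers, both centres R, E-alkene) | O=C(/C=C/c1cc(OCC=C)c2oc(-c3ccc(OCC=C)c(OCC=C)c3)c(C(=O)O[C@H](Cc3ccc(OCC=C)c(OCC=C)c3)C(=O)OCC=C)c2c1)O[C@H](Cc1ccc(OCC=C)c(OCC=C)c1)C(=O)OCC=C | intermediate
29 | schizotenuin A | O=C(/C=C/c1cc(O)c2oc(-c3ccc(O)c(O)c3)c(C(=O)O[C@H](Cc3ccc(O)c(O)c3)C(=O)O)c2c1)O[C@H](Cc1ccc(O)c(O)c1)C(=O)O | target

## Step count and least certain steps

Total: 15 steps. Longest linear sequence: 13 steps (steps 1 to 10, then 13, 14, 15); steps 11 and 12 form the side branch.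

**Step 6 (key step).**
- Risk: acidolysis of the tert-butyl ester by the acetic acid that accumulates at 120 °C. Intermolecular acylation (oligomerization) of the ketene may also compete with ring closure, because closure needs the s-cis conformer beside a crowded ester.
- Fallback: from 12, 1-chloro-N,N,2-trimethylpropenylamine under neutral conditions would give the acid chloride (E)-tert-butyl 2-[3,4-bis(allyloxy)phenyl]-4-[4-chloro-2-(methoxycarbonyl)-4-oxobut-1-enyl]furan-3-carboxylate F1. Slow addition of F1 to Et3N in toluene at room temperature generates the same ketene 14 by dehydrochlorination at high dilution and without acid. Closure to 15 and tautomerization then give phenol 16, which is not acetylated in this medium and would be isolated. K2CO3 and allyl bromide in DMF convert 16 through phenoxide 18 into 19, where the route is rejoined; acetate 17 and the methanolysis stage of step 7 are bypassed.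

**Step 3.**
- Risk: C-alkylation of the keto ester at a CH2Cl carbon in competition with addition to the carbonyl, which after ring closure would place the chloromethyl group at C5 instead of C4. Elimination of the tertiary sulfonate may also be sluggish.
- Fallback: from 4, Feist–Bénary condensation with ethyl bromopyruvate, whose ketone is electrophilic enough to ensure carbonyl addition first, would give with iPr2NEt the racemic 3-tert-butyl 4-ethyl 2-[3,4-bis(allyloxy)phenyl]-4-hydroxy-4,5-dihydrofuran-3,4-dicarboxylate F2. MsCl and iPr2NEt convert F2 into its tertiary methanesulfonate, 3-tert-butyl 4-ethyl 2-[3,4-bis(allyloxy)phenyl]-4-(methylsulfonyloxy)-4,5-dihydrofuran-3,4-dicarboxylate F3, which eliminates in the same flask to 3-tert-butyl 4-ethyl 2-[3,4-bis(allyloxy)phenyl]furan-3,4-dicarboxylate F4. iBu2AlH at −78 °C reduces the less hindered ethyl ester to tert-butyl 2-[3,4-bis(allyloxy)phenyl]-4-(hydroxymethyl)furan-3-carboxylate F5, and MnO2 oxidation returns to the route at aldehyde 9, bypassing 8 and step 4.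

**Step 5.**
- Risk: slow or reversible aldol addition to a donor-conjugated, crowded furan aldehyde; capture of the aldolate by the neighbouring ester; partial formation of the Z half-ester, which cannot close in step 6.
- Fallback: from 9, Wittig olefination with the stabilized ylide dimethyl 2-(triphenylphosphoranylidene)succinate in toluene at 90 °C would give dimethyl (E)-2-({5-[3,4-bis(allyloxy)phenyl]-4-(tert-butoxycarbonyl)furan-3-yl}methylene)succinate F6 under neutral conditions. One equivalent of LiOH at 0 °C then hydrolyses the saturated, unconjugated ester faster than the conjugated one and, after acidification, returns to the route at 12.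

**Step 13.**
- Risk: rearrangement of the O-acylisourea to the unreactive N-acylurea faster than acyl transfer, because the acid is flanked by the C2 aryl group and the alcohol is a weakly nucleophilic alpha-hydroxy ester.
- Fallback (double inversion, starting from 24 and 22): Mitsunobu reaction of 24 with chloroacetic acid (PPh3, diisopropyl azodicarboxylate) gives allyl (S)-3-[3,4-bis(allyloxy)phenyl]-2-(2-chloroacetoxy)propanoate F7. Thiourea removes the chloroacetyl group to give allyl (S)-3-[3,4-bis(allyloxy)phenyl]-2-hydroxypropanoate F8. A second Mitsunobu reaction of F8 with acid 22 as the nucleophile inverts the centre again and arrives at 27. The crowded acid then reacts through its carboxylate oxygen at an activated secondary carbon, not through attack at its hindered carbonyl.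

**Step 15.**
- Risk: incomplete cleavage of the nine allyl groups giving partly protected mixtures; air oxidation of the liberated catechols in the basic amine medium; conjugate addition of the amine to the propenoate.
- Fallback (two mechanistically different stages, starting from 28): Pd(PPh3)4 (zerovalent palladium) with a slight excess of pyrrolidine at 0 °C removes only the two allyl esters, carboxylate being by far the better leaving group, to give the diacid hepta-O-allyl schizotenuin A F9. Isomerization with H2-activated [Ir(cod)(PMePh2)2]PF6 (monovalent iridium) converts the aryl allyl ethers into hepta-O-[(E)-prop-1-enyl] schizotenuin A F10. Its enol ethers are hydrolysed by dilute aqueous HCl in acetone to give 29, with neither amine nor palladium present once the catechols are free.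

## Further compounds

F1 | step 6 | (E)-tert-butyl 2-[3,4-bis(allyloxy)phenyl]-4-[4-chloro-2-(methoxycarbonyl)-4-oxobut-1-enyl]furan-3-carboxylate (acid chloride of 12) | O=C(Cl)C/C(C(=O)OC)=C\c1coc(-c2ccc(OCC=C)c(OCC=C)c2)c1C(=O)OC(C)(C)C
F2 | step 3 | 3-tert-butyl 4-ethyl 2-[3,4-bis(allyloxy)phenyl]-4-hydroxy-4,5-dihydrofuran-3,4-dicarboxylate (racemic) | CCOC(=O)C1(O)COC(c2ccc(OCC=C)c(OCC=C)c2)=C1C(=O)OC(C)(C)C
F3 | step 3 | 3-tert-butyl 4-ethyl 2-[3,4-bis(allyloxy)phenyl]-4-(methylsulfonyloxy)-4,5-dihydrofuran-3,4-dicarboxylate (racemic) | CCOC(=O)C1(OS(C)(=O)=O)COC(c2ccc(OCC=C)c(OCC=C)c2)=C1C(=O)OC(C)(C)C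
F4 | step 3 | 3-tert-butyl 4-ethyl 2-[3,4-bis(allyloxy)phenyl]furan-3,4-dicarboxylate | CCOC(=O)c1coc(-c2ccc(OCC=C)c(OCC=C)c2)c1C(=O)OC(C)(C)C
F5 | step 3 | tert-butyl 2-[3,4-bis(allyloxy)phenyl]-4-(hydroxymethyl)furan-3-carboxylate | OCc1coc(-c2ccc(OCC=C)c(OCC=C)c2)c1C(=O)OC(C)(C)C
F6 | step 5 | dimethyl (E)-2-({5-[3,4-bis(allyloxy)phenyl]-4-(tert-butoxycarbonyl)furan-3-yl}methylene)succinate | COC(=O)C/C(C(=O)OC)=C\c1coc(-c2ccc(OCC=C)c(OCC=C)c2)c1C(=O)OC(C)(C)C
F7 | step 13 | allyl (S)-3-[3,4-bis(allyloxy)phenyl]-2-(2-chloroacetoxy)propanoate | ClCC(=O)O[C@@H](Cc1ccc(OCC=C)c(OCC=C)c1)C(=O)OCC=C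
F8 | step 13 | allyl (S)-3-[3,4-bis(allyloxy)phenyl]-2-hydroxypropanoate | O[C@@H](Cc1ccc(OCC=C)c(OCC=C)c1)C(=O)OCC=C
F9 | step 15 | hepta-O-allyl schizotenuin A (both carboxylic acids free, seven aryl allyl ethers) | O=C(/C=C/c1cc(OCC=C)c2oc(-c3ccc(OCC=C)c(OCC=C)c3)c(C(=O)O[C@H](Cc3ccc(OCC=C)c(OCC=C)c3)C(=O)O)c2c1)O[C@H](Cc1ccc(OCC=C)c(OCC=C)c1)C(=O)O
F10 | step 15 | hepta-O-[(E)-prop-1-enyl] schizotenuin A (both carboxylic acids free) | O=C(/C=C/c1cc(O/C=C/C)c2oc(-c3ccc(O/C=C/C)c(O/C=C/C)c3)c(C(=O)O[C@H](Cc3ccc(O/C=C/C)c(O/C=C/C)c3)C(=O)O)c2c1)O[C@H](Cc1ccc(O/C=C/C)c(O/C=C/C)c1)C(=O)O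
A1 | alternative 1 | 8-(benzyloxy)-2-[3,4-bis(benzyloxy)phenyl]-6-bromochroman-4-one (racemic flavanone) | O=C1CC(c2ccc(OCc3ccccc3)c(OCc3ccccc3)c2)Oc2c(OCc3ccccc3)cc(Br)cc12
A2 | alternative 1 | methyl trans-7-(benzyloxy)-2-[3,4-bis(benzyloxy)phenyl]-5-bromo-2,3-dihydrobenzofuran-3-carboxylate (racemic, one enantiomer drawn) | Brc1cc(OCc2ccccc2)c2O[C@H](c3ccc(OCc4ccccc4)c(OCc4ccccc4)c3)[C@@H](C(=O)OC)c2c1
A3 | alternative 2 | (E)-7-(benzyloxy)-2-[3,4-bis(benzyloxy)phenyl]-5-(2-carboxyvinyl)benzofuran-3-carboxylic acid | OC(=O)/C=C/c1cc(OCc2ccccc2)c2oc(-c3ccc(OCc4ccccc4)c(OCc4ccccc4)c3)c(C(=O)O)c2c1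
A4 | alternative 2 | 2-[3,4-bis(benzyloxy)phenyl]acetaldehyde | O=CCc1ccc(OCc2ccccc2)c(OCc2ccccc2)c1
A5 | alternative 2 | 2-isocyano-2,4,4-trimethylpentane (tert-octyl isocyanide) | [C-]#[N+]C(C)(C)CC(C)(C)C
A6 | alternative 2 | bis(alpha-acyloxy N-tert-octylcarboxamide) of the benzyl-protected core, both centres R | O=C(/C=C/c1cc(OCc2ccccc2)c2oc(-c3ccc(OCc4ccccc4)c(OCc4ccccc4)c3)c(C(=O)O[C@H](Cc3ccc(OCc4ccccc4)c(OCc4ccccc4)c3)C(=O)NC(C)(C)CC(C)(C)C)c2c1)O[C@H](Cc1ccc(OCc2ccccc2)c(OCc2ccccc2)c1)C(=O)NC(C)(C)CC(C)(C)C
A7 | alternative 3 | tert-butyl (R)-2-{[(E)-3-(3-{[3,4-bis(methoxymethoxy)phenyl]ethynyl}-4-hydroxy-5-(methoxymethoxy)phenyl)acryloyl]oxy}-3-[3,4-bis(methoxymethoxy)phenyl]propanoate | O=C(/C=C/c1cc(OCOC)c(O)c(C#Cc2ccc(OCOC)c(OCOC)c2)c1)O[C@H](Cc1ccc(OCOC)c(OCOC)c1)C(=O)OC(C)(C)C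
A8 | alternative 3 | tert-butyl (R)-3-[3,4-bis(methoxymethoxy)phenyl]-2-hydroxypropanoate | O[C@H](Cc1ccc(OCOC)c(OCOC)c1)C(=O)OC(C)(C)C
A9 | alternative 3 | hepta(methoxymethyl) ether bis(tert-butyl ester) of schizotenuin A | O=C(/C=C/c1cc(OCOC)c2oc(-c3ccc(OCOC)c(OCOC)c3)c(C(=O)O[C@H](Cc3ccc(OCOC)c(OCOC)c3)C(=O)OC(C)(C)C)c2c1)O[C@H](Cc1ccc(OCOC)c(OCOC)c1)C(=O)OC(C)(C)C
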